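## The problem

Compound 26 is a 1-aryltetralin lignan that carries an alkyl hydrogen sulfate; in the tetralin numbering used throughout, C1 bears ring C (4-hydroxy-3-methoxyphenyl), C2 the CH2OSO3H arm, C3 the CH2OH arm, C4 is a methylene, and C4a/C8a fuse ring A (6-OMe, 7-OH) to the saturated ring B. A synthesis has to build ring B onto ring A with three contiguous stereocentres, (1S,2R,3R), all trans. C1 is a diarylmethine that no later step can correct, so it must be set absolutely and early. C2 can then be set relative to C1, and C3 can be left to equilibration while its arm is at the carboxyl level, because the all-trans array is the all-equatorial one. The arms at C2 and C3 are primary carbinols of nearly equal reactivity, and only one is sulfated, so they should leave the ring-forming step in different oxidation states. The sulfate monoester is solvolysed by acid and must come late, and the two guaiacyl phenols, next to the doubly benzylic C1–H, invite oxidation and quinone methide formation and are best masked until the end. The enabling feature is the C2–C3 bond, which joins a carbon α to a carboxyl-level arm (C3) to a carbon whose one-carbon arm can be read as a degraded vinyl group (C2), the product pattern of an ester enolate Claisen rearrangement. Because ring A already links C4 to C1, the allylic ester can be tied back as a lactone, and the rearrangement then closes ring B.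

## Retrosynthesis

**Sulfate and phenols (26 ⇒ 25 ⇒ 24).** The three O–benzyl bonds and the S–O bond are cut first. All three hydroxyls that stay free in 26 are carried as benzyl ethers, so one hydrogenolysis ends the synthesis and the sulfate goes onto the only free hydroxyl of 24. The forward steps must sulfate a primary alcohol and then debenzylate without touching the sulfate.

**The two arms (24 ⇒ 22 ⇒ 21 ⇒ 20 ⇒ 18).** The C2 hydroxymethyl group is traced back to a vinyl group, which loses one carbon on oxidative cleavage. The C3 benzyloxymethyl group is traced back to a carboxylic acid. This removes any need to tell two equal carbinols apart. It also makes C3 epimerisable, so acid 18 may carry the wrong C3 configuration (2,3-cis) as long as C1 and C2 are right.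

**Ring B (18 ⇒ 15), the key cut.** The C2–C3 bond is cut and the allylic C–O bond is re-formed in a retro-[3,3] sense. This turns the vinyl acid 18 into the ten-membered (S,Z)-lactone 15. The neighbouring cuts at C1–C8a or C4–C4a are Friedel–Crafts closures that leave C1 or the arm differentiation to cation chemistry. An open-chain Claisen rearrangement across C2–C3 would make the bond but not the ring. Lactone 15 has one stereocentre instead of three and one ring-forming problem of a known kind. The forward reaction must enolise at C3 despite the acidic C1–H and must pass the configuration of C1 on to C2.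

**The macrocycle (15 ⇒ 14).** The (Z)-olefin is cut by retro-metathesis to the open-chain allyl ester 14. Lactonisation of a (Z)-hydroxy acid is the alternative closure, but it needs a separately built (Z)-allylic alcohol; it is kept as a fallback. The forward reaction must close a ten-membered ring at high dilution and give the (Z)-isomer.

**C1 (14 ⇒ 12 ⇒ 8 + 10).** Ester 14 comes from ethyl ester 12 and allyl alcohol 13 by ester exchange. In 12 the C1–ring C bond is cut: ring C enters as the aryl Grignard reagent 11 made from bromide 10, and C1 is formed by anti-SN2' substitution of the allylic picolinate 8. The carbinol configuration of 8 is thereby transferred to C1 in a predictable sense. A catalytic asymmetric arylation of an achiral cinnamyl electrophile is the neighbouring option; its sense of induction would have to be established first, so it is the fallback. The forward reaction must attack the benzylic γ-carbon and spare the ethyl ester.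

**The carbinol (8 ⇒ 7 ⇒ 6 ⇒ 4 + 5).** Picolinate 8 is the ester of allylic alcohol 7. Its stereocentre comes from reagent-controlled reduction of enone 6, and the enone from aldehyde 4 and the acetonyl ylide 5. The aldehyde carbon of 4 becomes C1 and the ylide carbon becomes C2.

**Ring A (4 ⇒ 2 + 3 ⇒ 1; 10 ⇒ 9).** The C4a–C4 bond is cut to aryl bromide 2 and the zinc homoenolate 3, which supplies C4, C3 and the carboxyl carbon in one step. Bromide 2 comes from aldehyde 1 by bromination. The pattern of 1 fits the target: the formyl carbon is para to the methoxy group (future C8a and C6) and the bromine enters para to the benzyloxy group (future C4a and C7). Bromide 10 is the benzyl ether of phenol 9.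

## Roads not taken

**Alternative 1:** The cut removes the C2–CH2OH bond and the C1–ring C bond. It leads back to the (3R)-dihydronaphthalene A1 (C1=C2 olefin, C3 bearing CH2OBn), formaldehyde A2 and guaiacol A3. In the forward sense dimethylaluminium chloride A4 would activate A2 for Prins-type addition to C2 of the styrenic double bond, anti to the C3 substituent. The C1 cation, stabilised by the para methoxy group of ring A, would be held as its chloride and would then alkylate A3 para to the hydroxyl, giving A5.
- Merits: two skeletal bonds and two stereocentres arise from one preset centre in one operation. A5 already has the C2 arm free and the C3 arm benzylated, the right way round for sulfation. After masking the phenol only sulfation and hydrogenolysis would remain, so this road would be clearly shorter than the chosen one.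
- Weak points: the C1 cation can lose the C2 proton, and the resulting dihydronaphthalenes aromatise easily. Facial control at C2 rests on one allylic substituent in a flexible half-chair. A3 can react para to either oxygen or at oxygen, and its hydroxyl consumes A4. C1 is set only under cation control. A1 is oxidation-prone and needs its own asymmetric synthesis.
- Comparison: against the brevity of this road the chosen plan sets a separate, understood control element for each stereocentre (chirality transfer for C1, allylic strain for C2, equilibration for C3). It also never generates a benzylic cation beside a free phenol.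

**Alternative 2:** Both bonds to C4 are cut (C3–C4 and C4–C4a). C4 then comes from A2, and the precursor is the open-chain aldehyde A6, which already holds C1 and C2. Forward, a secondary amine would mediate the α-methylenation of A6 by A2 (Mannich addition, then elimination of the amine), which forms C3–C4. The free phenol of ring A would then drive a conjugate Friedel–Crafts attack of its para position on the new CH2 (6-endo), closing ring B and giving A7. C3 is set by protonation and can equilibrate to trans.
- Merits: ring B closes by an ordinary six-membered cyclisation with no medium ring. C3 is under the same thermodynamic control as in the chosen plan, and C4 costs nothing.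
- Weak points: the stereochemical burden moves to A6, with two adjacent centres in an open chain, one of them a diarylmethine whose aryl groups differ only in their masking. Ring A can also attack through the position ortho to its hydroxyl, which closes a six-membered ring as well. At the α-methylenated stage the material can polymerise or add the phenol oxygen. A7 still needs reduction and protecting-group exchange at three sites around the sulfation.
- Comparison: the ring closure of this road is less risky than a ten-membered metathesis followed by a ring contraction. The chosen plan offers in return that C2 and ring B arise together from C1 alone, so only one stereocentre needs an external chiral reagent, and that the arms come out differentiated without later exchange of protecting groups.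

**Alternative 3:** The two bonds from C1 to aryl carbons are cut (C1–C8a and C1–ring C). C1 becomes the anomeric carbon of lactol A8, a cis-disubstituted tetrahydrofuranol carrying the ring A benzyl group and the silylated C2 arm. Forward, acid would ionise A8, and ring A would attack the oxocarbenium carbon para to its methoxy group and close ring B. The benzylic C1–O bond formed in this way would ionise a second time, and A3 would add para to its hydroxyl, anti to the C2 substituent. This frees the hydroxyl of the C3 arm and gives A9.
- Merits: this is the most convergent of the four roads. Ring C enters as the cheapest possible reagent. The route would very probably be shorter than the chosen one.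
- Weak points: the second ionisation competes with loss of the C2 proton and aromatisation. A3 again raises the regiochemical question and must be used in excess. The C1 configuration depends on the face selectivity of a cation capture. In A9 the free arm is the C3 one, the opposite of what the target needs, so protection of that hydroxyl and the phenol, desilylation, sulfation and deprotection must follow.
- Comparison: the chosen plan is longer. It sets against this an early, absolute definition of C1 that never passes through a cation, the entry of ring C as a preformed para-substituted aryl metal, and arms differentiated in the required sense.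

Key step: step 10

## Route

Remark 1: the hydrogen sulfates 25 and 26 are written in the acid form of the target; in practice they would be handled as sodium salts, and 26 would be released by a final cation exchange.

Remark 2: the sense of the reduction in step 4 is assigned on the premise that the arylvinyl group acts as the large ketone substituent, as aryl and alkenyl groups do in methyl ketones.

Step 1
Reactants: 1 3-(benzyloxy)-4-methoxybenzaldehyde
Product: 2 5-(benzyloxy)-2-bromo-4-methoxybenzaldehyde
Conditions: Br2, NaOAc, AcOH, rt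
Reagents that add atoms: bromine, BrBr
Why: Electrophilic aromatic bromination; the position para to the benzyloxy group and ortho to the formyl group is the most activated unhindered site of a 3,4-dialkoxybenzaldehyde, which places the halogen on the future C4a.

Step 2
Reactants: 2 5-(benzyloxy)-2-bromo-4-methoxybenzaldehyde; 3 (3-ethoxy-3-oxopropyl)zinc bromide (BrZnCH2CH2CO2Et)
Product: 4 ethyl 3-[4-(benzyloxy)-2-formyl-5-methoxyphenyl]propanoate
Conditions: Pd(OAc)2 (cat.), SPhos (cat.), THF, rt to 50 °C
Reagents that add atoms: none
Why: Negishi sp2–sp3 cross-coupling; the ortho-formyl aryl bromide adds readily to zerovalent palladium, and alkylzinc halides leave aldehydes and esters alone under these conditions, so C4, C3 and the carboxyl carbon are attached to C4a in one step.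

Step 3
Reactants: 4 ethyl 3-[4-(benzyloxy)-2-formyl-5-methoxyphenyl]propanoate; 5 1-(triphenyl-λ5-phosphanylidene)propan-2-one
Product: 6 ethyl 3-{4-(benzyloxy)-5-methoxy-2-[(1E)-3-oxobut-1-en-1-yl]phenyl}propanoate
Conditions: PhMe, 110 °C
Reagents that add atoms: none
Why: Wittig olefination with a stabilised acyl ylide, which should give the (E)-enone and does not touch the ester; the aldehyde carbon becomes C1 and the ylide carbon C2.

Step 4
Reactants: 6 ethyl 3-{4-(benzyloxy)-5-methoxy-2-[(1E)-3-oxobut-1-en-1-yl]phenyl}propanoate
Product: 7 ethyl 3-{4-(benzyloxy)-2-[(1E,3S)-3-hydroxybut-1-en-1-yl]-5-methoxyphenyl}propanoate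
Conditions: (R)-2-methyl-CBS-oxazaborolidine (cat.), catecholborane, PhMe, −78 °C
Reagents that add atoms: none
Why: Corey–Bakshi–Shibata reduction; the ketone binds to the catalyst with the arylvinyl group as the large substituent, so the (R)-catalyst should deliver hydride to the face that gives the (S)-carbinol, and catecholborane at −78 °C gives 1,2-reduction only and spares the ester.

Step 5
Reactants: 7 ethyl 3-{4-(benzyloxy)-2-[(1E,3S)-3-hydroxybut-1-en-1-yl]-5-methoxyphenyl}propanoate
Product: 8 (2S,3E)-4-[5-(benzyloxy)-2-(3-ethoxy-3-oxopropyl)-4-methoxyphenyl]but-3-en-2-yl pyridine-2-carboxylate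
Conditions: pyridine-2-carboxylic acid, DCC, DMAP (cat.), CH2Cl2, 0 °C to rt
Reagents that add atoms: pyridine-2-carboxylic acid (picolinic acid), OC(=O)c1ccccn1
Why: Steglich esterification at oxygen, which leaves the carbinol configuration unchanged; the picolinate is installed as a chelating leaving group for step 7.

Step 6
Reactants: 9 4-bromo-2-methoxyphenol
Product: 10 1-(benzyloxy)-4-bromo-2-methoxybenzene
Conditions: BnBr, K2CO3, acetone, reflux
Reagents that add atoms: benzyl bromide, BrCc1ccccc1
Why: Williamson ether synthesis on a phenol; the benzyl group is the one removed from all positions in the last step.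

Step 7
Reactants: 8 (2S,3E)-4-[5-(benzyloxy)-2-(3-ethoxy-3-oxopropyl)-4-methoxyphenyl]but-3-en-2-yl pyridine-2-carboxylate; 10 1-(benzyloxy)-4-bromo-2-methoxybenzene
Product: 12 ethyl 3-{4-(benzyloxy)-2-[(1S,2E)-1-[4-(benzyloxy)-3-methoxyphenyl]but-2-en-1-yl]-5-methoxyphenyl}propanoate, via arylmagnesium bromide 11 (not isolated)
Conditions: 10, Mg, THF, 40 °C (gives 11); CuBr·SMe2 (cat.), then 8, THF, −40 to 0 °C
Reagents that add atoms: magnesium (retained in 11 only), [Mg]
Why: Copper-catalysed anti-SN2' substitution of a secondary allylic picolinate by an aryl Grignard reagent with 1,3-chirality transfer; magnesium chelated by the picolinate activates the C–O bond, and the arylcopper attacks the γ-carbon anti to the leaving group in the conformer whose carbinol hydrogen eclipses the olefin. The (S)-carbinol should therefore give (S)-C1 and an (E)-olefin, and the low temperature protects the ethyl ester.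

Step 8
Reactants: 12 ethyl 3-{4-(benzyloxy)-2-[(1S,2E)-1-[4-(benzyloxy)-3-methoxyphenyl]but-2-en-1-yl]-5-methoxyphenyl}propanoate; 13 prop-2-en-1-ol (allyl alcohol)
Product: 14 prop-2-en-1-yl 3-{4-(benzyloxy)-2-[(1S,2E)-1-[4-(benzyloxy)-3-methoxyphenyl]but-2-en-1-yl]-5-methoxyphenyl}propanoate
Conditions: Ti(OiPr)4 (cat.), 13 as solvent, 90 °C
Reagents that add atoms: none
Why: Titanate-catalysed transesterification driven by the excess of allyl alcohol; the neutral conditions leave the doubly benzylic, allylic C1–H untouched.

Step 9
Reactants: 14 prop-2-en-1-yl 3-{4-(benzyloxy)-2-[(1S,2E)-1-[4-(benzyloxy)-3-methoxyphenyl]but-2-en-1-yl]-5-methoxyphenyl}propanoate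
Product: 15 (S,Z)-ten-membered benzolactone (propanoate arm on C4a esterified with the allylic oxygen of the (Z)-CH=CH–CH2O unit on C1; see compound list)
Conditions: second-generation Grubbs catalyst (H2IMes)(PCy3)Cl2Ru=CHPh (cat.), 1,4-benzoquinone (cat.), PhMe (about 1 mM), 80 °C
Reagents that add atoms: none
Why: Ring-closing olefin metathesis at high dilution with loss of propene; under the equilibrating conditions of this catalyst the (Z)-olefin should prevail, being the less strained isomer in a ten-membered ring that already holds a cis arene unit and an s-trans ester. Benzoquinone suppresses ruthenium hydride olefin migration, and C1 is not involved.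

Step 10
Reactants: 15 (S,Z)-ten-membered benzolactone
Product: 18 (1S,2R,3S)-7-(benzyloxy)-1-[4-(benzyloxy)-3-methoxyphenyl]-2-ethenyl-6-methoxy-1,2,3,4-tetrahydronaphthalene-3-carboxylic acid, via ketene trimethylsilyl acetal 16 (not isolated), via trimethylsilyl ester 17 (not isolated)
Conditions: LiN(iPr)2 added to 15 and Me3SiCl–Et3N, THF, −78 °C; to rt; then PhMe, 80 °C; 1 M HCl–THF, rt
Reagents that add atoms: chlorotrimethylsilane (silyl group of 16 and 17 only), C[Si](C)(C)Cl
Why: Kinetic deprotonation at C3 in the presence of the silyl chloride gives ketene silyl acetal 16, whose C3=C(OSi) bond lies inside the ten-membered ring with C4 and the ring oxygen cis, as the ring demands and as a lithium amide in THF gives in any case. On warming, a [3,3] sigmatropic shift (Ireland–Claisen rearrangement) joins C3 to the olefin carbon next to C1, the future C2, while the allylic C–O bond breaks, leaving a silyl ester on C3 and a vinyl group on C2. The closest known reaction type is the Ireland–Claisen ring contraction of macrocyclic allylic lactones to 2-alkenylcycloalkanecarboxylic acids, here applied to a benzo-fused ten-membered ring. Ring B closes by this transannular C–C bond formation, a ten-to-six ring contraction in which C4, C4a, C8a and C1 tether the two termini; because both termini carry the tether on their cis positions, only a boat-like transition state is possible. C3 is set by that boat and the fixed ketene acetal geometry, which place the carboxyl and vinyl groups cis on ring B. C2 is set by C1: allylic 1,3-strain across the (Z)-olefin holds the C1–H in the olefin plane, C8a then lies on the face from which the tethered C3 must arrive and the ring C aryl on the other, so the new bond forms anti to the aryl group and C1/C2 come out trans. The step needs site selectivity in the deprotonation (C3–H against the doubly benzylic, allylic C1–H), secured by the carbonyl-directed kinetic base at −78 °C with immediate silylation, and it needs the (Z)-olefin of 15, on which the strain argument rests. Mild acid hydrolysis of silyl ester 17 then gives acid 18.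

Step 11
Reactants: 18 (1S,2R,3S)-7-(benzyloxy)-1-[4-(benzyloxy)-3-methoxyphenyl]-2-ethenyl-6-methoxy-1,2,3,4-tetrahydronaphthalene-3-carboxylic acid
Product: 20 methyl (1S,2R,3R)-7-(benzyloxy)-1-[4-(benzyloxy)-3-methoxyphenyl]-2-ethenyl-6-methoxy-1,2,3,4-tetrahydronaphthalene-3-carboxylate, via 2,3-cis methyl ester 19 (not isolated)
Conditions: Me3SiCHN2, PhMe–MeOH, 0 °C; evaporate; NaOMe, MeOH–THF, 60 °C
Reagents that add atoms: trimethylsilyldiazomethane (supplies the ester CH3 carbon), C[Si](C)(C)C=[N+]=[N-]
Why: O-Methylation of the acid followed by methoxide-mediated epimerisation through the ester enolate; the 2,3-trans ester has all three ring B substituents equatorial and should dominate at equilibrium, while C1 and C2 carry no proton acidic enough to exchange.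

Step 12
Reactants: 20 methyl (1S,2R,3R)-7-(benzyloxy)-1-[4-(benzyloxy)-3-methoxyphenyl]-2-ethenyl-6-methoxy-1,2,3,4-tetrahydronaphthalene-3-carboxylate
Product: 21 [(1S,2R,3R)-7-(benzyloxy)-1-[4-(benzyloxy)-3-methoxyphenyl]-2-ethenyl-6-methoxy-1,2,3,4-tetrahydronaphthalen-3-yl]methanol
Conditions: LiAlH4, THF, 0 °C
Reagents that add atoms: none
Why: Hydride reduction of the ester to the primary alcohol; no stereocentre is touched.

Step 13
Reactants: 21 [(1S,2R,3R)-7-(benzyloxy)-1-[4-(benzyloxy)-3-methoxyphenyl]-2-ethenyl-6-methoxy-1,2,3,4-tetrahydronaphthalen-3-yl]methanol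
Product: 22 (1S,2R,3R)-7-(benzyloxy)-3-[(benzyloxy)methyl]-1-[4-(benzyloxy)-3-methoxyphenyl]-2-ethenyl-6-methoxy-1,2,3,4-tetrahydronaphthalene
Conditions: NaH, BnBr, Bu4NI (cat.), THF–DMF, 0 °C to rt
Reagents that add atoms: benzyl bromide, BrCc1ccccc1
Why: Williamson etherification; the C3 arm is masked with the group that the final hydrogenolysis removes, so the C2 arm will later be the only free hydroxyl.

Step 14
Reactants: 22 (1S,2R,3R)-7-(benzyloxy)-3-[(benzyloxy)methyl]-1-[4-(benzyloxy)-3-methoxyphenyl]-2-ethenyl-6-methoxy-1,2,3,4-tetrahydronaphthalene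
Product: 24 [(1S,2R,3R)-7-(benzyloxy)-3-[(benzyloxy)methyl]-1-[4-(benzyloxy)-3-methoxyphenyl]-6-methoxy-1,2,3,4-tetrahydronaphthalen-2-yl]methanol, via 2-carbaldehyde 23 (not isolated)
Conditions: OsO4 (cat.), NaIO4, 2,6-lutidine, dioxane–H2O, rt; extractive work-up; NaBH4, MeOH–THF, 0 °C
Reagents that add atoms: osmium tetroxide, O=[Os](=O)(=O)=O (delivers the new oxygen; regenerated by sodium periodate, [Na+].[O-]I(=O)(=O)=O)
Why: Lemieux–Johnson cleavage of the only olefin (osmylation, then periodate glycol cleavage), which spares the electron-rich arenes, followed by borohydride reduction of the crude aldehyde; the all-trans aldehyde is the thermodynamic C2 epimer, so enolisation should not erode C2.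

Step 15
Reactants: 24 [(1S,2R,3R)-7-(benzyloxy)-3-[(benzyloxy)methyl]-1-[4-(benzyloxy)-3-methoxyphenyl]-6-methoxy-1,2,3,4-tetrahydronaphthalen-2-yl]methanol
Product: 25 [(1S,2R,3R)-7-(benzyloxy)-3-[(benzyloxy)methyl]-1-[4-(benzyloxy)-3-methoxyphenyl]-6-methoxy-1,2,3,4-tetrahydronaphthalen-2-yl]methyl hydrogen sulfate
Conditions: SO3·pyridine, pyridine, rt; aq. NaHCO3 work-up (handled as the sodium salt)
Reagents that add atoms: sulfur trioxide–pyridine complex, [O-]S(=O)(=O)[n+]1ccccc1
Why: O-Sulfation of a primary alcohol with the sulfur trioxide–amine complex; 24 has no other free hydroxyl, so no selectivity is asked for.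

Step 16
Reactants: 25 [(1S,2R,3R)-7-(benzyloxy)-3-[(benzyloxy)methyl]-1-[4-(benzyloxy)-3-methoxyphenyl]-6-methoxy-1,2,3,4-tetrahydronaphthalen-2-yl]methyl hydrogen sulfate
Product: 26 [(1S,2R,3R)-7-hydroxy-1-(4-hydroxy-3-methoxyphenyl)-3-(hydroxymethyl)-6-methoxy-1,2,3,4-tetrahydronaphthalen-2-yl]methyl hydrogen sulfate
Conditions: H2 (1 atm), Pd/C, MeOH, rt; then Dowex 50W (H+ form), 0 °C, freeze-drying
Reagents that add atoms: none
Why: Catalytic hydrogenolysis of two aryl benzyl ethers and one alkyl benzyl ether; a sulfate monoester salt is inert to hydrogen over palladium, and the pyridine of step 15 is removed beforehand because amines retard O-debenzylation. Cold cation exchange then gives the acid form.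

## Compound list

1 | 3-(benzyloxy)-4-methoxybenzaldehyde | COc1ccc(C=O)cc1OCc1ccccc1 | starting material
2 | 5-(benzyloxy)-2-bromo-4-methoxybenzaldehyde | COc1cc(Br)c(C=O)cc1OCc1ccccc1 | intermediate
3 | (3-ethoxy-3-oxopropyl)zinc bromide | CCOC(=O)CC[Zn]Br | starting material
4 | ethyl 3-[4-(benzyloxy)-2-formyl-5-methoxyphenyl]propanoate | CCOC(=O)CCc1cc(OC)c(OCc2ccccc2)cc1C=O | intermediate
5 | 1-(triphenyl-λ5-phosphanylidene)propan-2-one | CC(=O)C=P(c1ccccc1)(c1ccccc1)c1ccccc1 | starting material
6 | ethyl 3-{4-(benzyloxy)-5-methoxy-2-[(1E)-3-oxobut-1-en-1-yl]phenyl}propanoate | CCOC(=O)CCc1cc(OC)c(OCc2ccccc2)cc1/C=C/C(C)=O | intermediate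
7 | ethyl 3-{4-(benzyloxy)-2-[(1E,3S)-3-hydroxybut-1-en-1-yl]-5-methoxyphenyl}propanoate | CCOC(=O)CCc1cc(OC)c(OCc2ccccc2)cc1/C=C/[C@H](C)O | intermediate
8 | (2S,3E)-4-[5-(benzyloxy)-2-(3-ethoxy-3-oxopropyl)-4-methoxyphenyl]but-3-en-2-yl pyridine-2-carboxylate | CCOC(=O)CCc1cc(OC)c(OCc2ccccc2)cc1/C=C/[C@H](C)OC(=O)c1ccccn1 | intermediate
9 | 4-bromo-2-methoxyphenol | COc1cc(Br)ccc1O | starting material
10 | 1-(benzyloxy)-4-bromo-2-methoxybenzene | COc1cc(Br)ccc1OCc1ccccc1 | intermediate
11 | [4-(benzyloxy)-3-methoxyphenyl]magnesium bromide | COc1cc([Mg]Br)ccc1OCc1ccccc1 | intermediate (not isolated)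
12 | ethyl 3-{4-(benzyloxy)-2-[(1S,2E)-1-[4-(benzyloxy)-3-methoxyphenyl]but-2-en-1-yl]-5-methoxyphenyl}propanoate | COc1cc([C@H](/C=C/C)c2cc(OCc3ccccc3)c(OC)cc2CCC(=O)OCC)ccc1OCc1ccccc1 | intermediate
13 | prop-2-en-1-ol (allyl alcohol) | C=CCO | starting material
14 | prop-2-en-1-yl 3-{4-(benzyloxy)-2-[(1S,2E)-1-[4-(benzyloxy)-3-methoxyphenyl]but-2-en-1-yl]-5-methoxyphenyl}propanoate | COc1cc([C@H](/C=C/C)c2cc(OCc3ccccc3)c(OC)cc2CCC(=O)OCC=C)ccc1OCc1ccccc1 | intermediate
15 | (S,Z)-ten-membered benzolactone: ring A (6-OMe, 7-OBn) carries on C4a a CH2CH2C(=O)O chain whose oxygen is bonded to the CH2 of a (Z)-CH=CH–CH2 unit attached to C1; C1 (S) is bonded to C8a and carries H and the 4-(benzyloxy)-3-methoxyphenyl group | COc1cc([C@H]2c3cc(OCc4ccccc4)c(OC)cc3CCC(=O)OC/C=C\2)ccc1OCc1ccccc1 | intermediate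
16 | ketene trimethylsilyl acetal of 15: C3=C(OSiMe3) inside the ring with C4 and the ring oxygen cis; C1 (S) and the (Z)-olefin unchanged | COc1cc([C@H]2c3cc(OCc4ccccc4)c(OC)cc3C/C=C(/O[Si](C)(C)C)OC/C=C\2)ccc1OCc1ccccc1 | intermediate (not isolated)
17 | trimethylsilyl (1S,2R,3S)-7-(benzyloxy)-1-[4-(benzyloxy)-3-methoxyphenyl]-2-ethenyl-6-methoxy-1,2,3,4-tetrahydronaphthalene-3-carboxylate | COc1cc([C@H]2c3cc(OCc4ccccc4)c(OC)cc3C[C@H](C(=O)O[Si](C)(C)C)[C@@H]2C=C)ccc1OCc1ccccc1 | intermediate (not isolated)
18 | (1S,2R,3S)-7-(benzyloxy)-1-[4-(benzyloxy)-3-methoxyphenyl]-2-ethenyl-6-methoxy-1,2,3,4-tetrahydronaphthalene-3-carboxylic acid (1,2-trans, 2,3-cis) | COc1cc([C@H]2c3cc(OCc4ccccc4)c(OC)cc3C[C@H](C(=O)O)[C@@H]2C=C)ccc1OCc1ccccc1 | intermediate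
19 | methyl (1S,2R,3S)-7-(benzyloxy)-1-[4-(benzyloxy)-3-methoxyphenyl]-2-ethenyl-6-methoxy-1,2,3,4-tetrahydronaphthalene-3-carboxylate (2,3-cis) | COc1cc([C@H]2c3cc(OCc4ccccc4)c(OC)cc3C[C@H](C(=O)OC)[C@@H]2C=C)ccc1OCc1ccccc1 | intermediate (not isolated)
20 | methyl (1S,2R,3R)-7-(benzyloxy)-1-[4-(benzyloxy)-3-methoxyphenyl]-2-ethenyl-6-methoxy-1,2,3,4-tetrahydronaphthalene-3-carboxylate (all-trans) | COc1cc([C@H]2c3cc(OCc4ccccc4)c(OC)cc3C[C@@H](C(=O)OC)[C@@H]2C=C)ccc1OCc1ccccc1 | intermediate
21 | [(1S,2R,3R)-7-(benzyloxy)-1-[4-(benzyloxy)-3-methoxyphenyl]-2-ethenyl-6-methoxy-1,2,3,4-tetrahydronaphthalen-3-yl]methanol | COc1cc([C@H]2c3cc(OCc4ccccc4)c(OC)cc3C[C@@H](CO)[C@@H]2C=C)ccc1OCc1ccccc1 | intermediate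
22 | (1S,2R,3R)-7-(benzyloxy)-3-[(benzyloxy)methyl]-1-[4-(benzyloxy)-3-methoxyphenyl]-2-ethenyl-6-methoxy-1,2,3,4-tetrahydronaphthalene | COc1cc([C@H]2c3cc(OCc4ccccc4)c(OC)cc3C[C@@H](COCc3ccccc3)[C@@H]2C=C)ccc1OCc1ccccc1 | intermediate
23 | (1S,2R,3R)-7-(benzyloxy)-3-[(benzyloxy)methyl]-1-[4-(benzyloxy)-3-methoxyphenyl]-6-methoxy-1,2,3,4-tetrahydronaphthalene-2-carbaldehyde | COc1cc([C@H]2c3cc(OCc4ccccc4)c(OC)cc3C[C@@H](COCc3ccccc3)[C@@H]2C=O)ccc1OCc1ccccc1 | intermediate (not isolated)
24 | [(1S,2R,3R)-7-(benzyloxy)-3-[(benzyloxy)methyl]-1-[4-(benzyloxy)-3-methoxyphenyl]-6-methoxy-1,2,3,4-tetrahydronaphthalen-2-yl]methanol | COc1cc([C@H]2c3cc(OCc4ccccc4)c(OC)cc3C[C@@H](COCc3ccccc3)[C@@H]2CO)ccc1OCc1ccccc1 | intermediate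
25 | [(1S,2R,3R)-7-(benzyloxy)-3-[(benzyloxy)methyl]-1-[4-(benzyloxy)-3-methoxyphenyl]-6-methoxy-1,2,3,4-tetrahydronaphthalen-2-yl]methyl hydrogen sulfate | COc1cc([C@H]2c3cc(OCc4ccccc4)c(OC)cc3C[C@@H](COCc3ccccc3)[C@@H]2COS(=O)(=O)O)ccc1OCc1ccccc1 | intermediate
26 | [(1S,2R,3R)-7-hydroxy-1-(4-hydroxy-3-methoxyphenyl)-3-(hydroxymethyl)-6-methoxy-1,2,3,4-tetrahydronaphthalen-2-yl]methyl hydrogen sulfate | COc1cc([C@H]2c3cc(O)c(OC)cc3C[C@@H](CO)[C@@H]2COS(=O)(=O)O)ccc1O | target

## Step count and weak points

Total step count: 16. Longest linear sequence: 15 (steps 1–5 and 7–16 from 1; step 6 is a one-step side branch from 9).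

**Step 10 (key step).**
- Risk: the base may also remove the doubly benzylic, allylic C1–H, which would lead to loss of configuration at C1 or olefin migration. The lactone enolate may fragment before it is silylated. Transmission from C1 to C2 may be incomplete if the ring favours a conformer in which the aryl group, not the hydrogen, eclipses the olefin.
- First response within the approach: soft enolisation (Me3SiOTf, Et3N).
- Fallback, the same bond by a different mechanism, setting out from 15 and returning at 20: methanolysis of 15 (K2CO3, MeOH) would open the lactone to the (Z)-hydroxy methyl ester F1. MsCl, LiCl and 2,6-lutidine in DMF would convert it in one operation, without allylic transposition, into the (Z)-allylic chloride F2. KN(SiMe3)2 in THF at −78 °C would then close ring B by intramolecular enolate SN2' alkylation (6-exo), C3 attacking the same olefin carbon under the same allylic-strain control from C1. The resulting C3 epimers (19 and 20) would be equilibrated with NaOMe to 20.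

**Step 9.**
- Risk: ring strain may divert the metathesis to oligomerisation. Partial formation of the (E)-olefin and ruthenium hydride migration of the double bond into conjugation at C1 are further hazards.
- Fallback, setting out from 12 and returning at 15: ozonolysis of the propenyl group with a reductive quench in the same flask (O3, CH2Cl2–MeOH, −78 °C; then NaBH4, −78 to 0 °C) would give the 2,2-diarylethanol F3. The quench is applied cold because C1 is α to a carbonyl group at the cleavage stage and could otherwise be lost by enolisation. I2, PPh3 and imidazole would give the iodide F4, and PPh3 in hot MeCN the phosphonium iodide F5. Deprotonation of F5 (NaN(SiMe3)2, THF, −78 °C) and addition of (tert-butyldimethylsilyloxy)acetaldehyde would give the (Z)-allylic silyl ether F6 by the Z-selective Wittig reaction of a non-stabilised ylide. Bu4NF would give the (Z)-hydroxy ethyl ester F7, and LiOH the (Z)-hydroxy acid F8. Yamaguchi lactonisation (2,4,6-trichlorobenzoyl chloride, Et3N; DMAP, PhMe, high dilution) would give 15. Irreversible acylation escapes the ring-opening equilibrium that works against metathesis, and the olefin geometry is fixed beforehand.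

**Step 7.**
- Risk: substitution at the carbinol carbon instead of the hindered benzylic γ-carbon, since γ-attack gives up styrene conjugation. Partial ionisation of the electron-rich allylic picolinate would erode the chirality transfer. The Grignard reagent may add to the ethyl ester. A higher copper loading is the first adjustment.
- Fallback, catalyst control instead of leaving-group control, setting out from 4 and returning at 15: vinylmagnesium bromide (H2C=CHMgBr, THF, −78 °C) would add to the aldehyde of 4 to give the racemic allylic alcohol F9. PBr3 would convert it with allylic transposition into the (E)-cinnamyl bromide F10. Copper-catalysed asymmetric allylic arylation of F10 with Grignard reagent 11 would give the (S)-1,1-diarylpropene F11. The catalyst would be copper thiophene-2-carboxylate, Cu(O2CC4H3S), with a C2-symmetric chiral imidazolinium chloride as carbene precursor, in CH2Cl2 at −78 °C; the ligand antipode leading to (S) would have to be identified. Ester exchange as in step 8 would give the allyl ester F12, and metathesis as in step 9, now with loss of ethene, would give 15.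

**Step 16.**
- Risk: solvolytic loss of the sulfate if the medium turns acidic during hydrogenolysis, and slow cleavage of the alkyl benzyl ether.
- Fallback, a masked sulfate, setting out from 24 and returning at 26: 2,2,2-trichloroethyl chlorosulfate (Et3N, DMAP, THF) would convert 24 into the neutral sulfate diester F13. Catalytic transfer hydrogenolysis (Pd/C, HCO2NH4, MeOH) would then remove the three benzyl groups and the trichloroethyl group together and deliver 26 as its ammonium salt, to be protonated by cation exchange as in step 16.

## Further compounds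

F1 | step 10 | methyl 3-{4-(benzyloxy)-2-[(1S,2Z)-1-[4-(benzyloxy)-3-methoxyphenyl]-4-hydroxybut-2-en-1-yl]-5-methoxyphenyl}propanoate | COc1cc([C@H](/C=C\CO)c2cc(OCc3ccccc3)c(OC)cc2CCC(=O)OC)ccc1OCc1ccccc1
F2 | step 10 | methyl 3-{4-(benzyloxy)-2-[(1S,2Z)-1-[4-(benzyloxy)-3-methoxyphenyl]-4-chlorobut-2-en-1-yl]-5-methoxyphenyl}propanoate | COc1cc([C@H](/C=C\CCl)c2cc(OCc3ccccc3)c(OC)cc2CCC(=O)OC)ccc1OCc1ccccc1
F3 | step 9 | ethyl 3-{4-(benzyloxy)-2-[(1S)-1-[4-(benzyloxy)-3-methoxyphenyl]-2-hydroxyethyl]-5-methoxyphenyl}propanoate | COc1cc([C@H](CO)c2cc(OCc3ccccc3)c(OC)cc2CCC(=O)OCC)ccc1OCc1ccccc1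
F4 | step 9 | ethyl 3-{4-(benzyloxy)-2-[(1S)-1-[4-(benzyloxy)-3-methoxyphenyl]-2-iodoethyl]-5-methoxyphenyl}propanoate | COc1cc([C@H](CI)c2cc(OCc3ccccc3)c(OC)cc2CCC(=O)OCC)ccc1OCc1ccccc1
F5 | step 9 | {(2S)-2-[5-(benzyloxy)-2-(3-ethoxy-3-oxopropyl)-4-methoxyphenyl]-2-[4-(benzyloxy)-3-methoxyphenyl]ethyl}triphenylphosphonium iodide | COc1cc([C@H](C[P+](c2ccccc2)(c2ccccc2)c2ccccc2)c2cc(OCc3ccccc3)c(OC)cc2CCC(=O)OCC)ccc1OCc1ccccc1.[I-]
F6 | step 9 | ethyl 3-{4-(benzyloxy)-2-[(1S,2Z)-1-[4-(benzyloxy)-3-methoxyphenyl]-4-[(tert-butyldimethylsilyl)oxy]but-2-en-1-yl]-5-methoxyphenyl}propanoate | COc1cc([C@H](/C=C\CO[Si](C)(C)C(C)(C)C)c2cc(OCc3ccccc3)c(OC)cc2CCC(=O)OCC)ccc1OCc1ccccc1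
F7 | step 9 | ethyl 3-{4-(benzyloxy)-2-[(1S,2Z)-1-[4-(benzyloxy)-3-methoxyphenyl]-4-hydroxybut-2-en-1-yl]-5-methoxyphenyl}propanoate | COc1cc([C@H](/C=C\CO)c2cc(OCc3ccccc3)c(OC)cc2CCC(=O)OCC)ccc1OCc1ccccc1
F8 | step 9 | 3-{4-(benzyloxy)-2-[(1S,2Z)-1-[4-(benzyloxy)-3-methoxyphenyl]-4-hydroxybut-2-en-1-yl]-5-methoxyphenyl}propanoic acid | COc1cc([C@H](/C=C\CO)c2cc(OCc3ccccc3)c(OC)cc2CCC(=O)O)ccc1OCc1ccccc1
F9 | step 7 | ethyl 3-[4-(benzyloxy)-2-(1-hydroxyprop-2-en-1-yl)-5-methoxyphenyl]propanoate (racemic) | CCOC(=O)CCc1cc(OC)c(OCc2ccccc2)cc1C(O)C=C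
F10 | step 7 | ethyl 3-{4-(benzyloxy)-2-[(1E)-3-bromoprop-1-en-1-yl]-5-methoxyphenyl}propanoate | CCOC(=O)CCc1cc(OC)c(OCc2ccccc2)cc1/C=C/CBr
F11 | step 7 | ethyl 3-{4-(benzyloxy)-2-[(1S)-1-[4-(benzyloxy)-3-methoxyphenyl]prop-2-en-1-yl]-5-methoxyphenyl}propanoate | COc1cc([C@H](C=C)c2cc(OCc3ccccc3)c(OC)cc2CCC(=O)OCC)ccc1OCc1ccccc1
F12 | step 7 | prop-2-en-1-yl 3-{4-(benzyloxy)-2-[(1S)-1-[4-(benzyloxy)-3-methoxyphenyl]prop-2-en-1-yl]-5-methoxyphenyl}propanoate | COc1cc([C@H](C=C)c2cc(OCc3ccccc3)c(OC)cc2CCC(=O)OCC=C)ccc1OCc1ccccc1
F13 | step 16 | [(1S,2R,3R)-7-(benzyloxy)-3-[(benzyloxy)methyl]-1-[4-(benzyloxy)-3-methoxyphenyl]-6-methoxy-1,2,3,4-tetrahydronaphthalen-2-yl]methyl 2,2,2-trichloroethyl sulfate | COc1cc([C@H]2c3cc(OCc4ccccc4)c(OC)cc3C[C@@H](COCc3ccccc3)[C@@H]2COS(=O)(=O)OCC(Cl)(Cl)Cl)ccc1OCc1ccccc1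
A1 | alternative 1 | (R)-configured dihydronaphthalene: C1=C2 olefin, C3 bearing CH2OBn, C4 methylene (target numbering), ring A with 6-OMe and 7-OBn | COc1cc2c(cc1OCc1ccccc1)C=C[C@H](COCc1ccccc1)C2
A2 | alternative 1 | formaldehyde | C=O
A3 | alternative 1 | guaiacol (2-methoxyphenol) | COc1ccccc1O
A4 | alternative 1 | dimethylaluminium chloride | C[Al](C)Cl
A5 | alternative 1 | [(1S,2R,3R)-7-(benzyloxy)-3-[(benzyloxy)methyl]-1-(4-hydroxy-3-methoxyphenyl)-6-methoxy-1,2,3,4-tetrahydronaphthalen-2-yl]methanol | COc1cc([C@H]2c3cc(OCc4ccccc4)c(OC)cc3C[C@@H](COCc3ccccc3)[C@@H]2CO)ccc1O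
A6 | alternative 2 | 3-{[(tert-butyldiphenylsilyl)oxy]methyl}-4-(3-hydroxy-4-methoxyphenyl)-4-[3-methoxy-4-(tosyloxy)phenyl]butanal, C4 and C3 configured as C1 and C2 of the target | COc1cc([C@@H](c2cc(O)c(OC)cc2)[C@@H](CO[Si](c2ccccc2)(c2ccccc2)C(C)(C)C)CC=O)ccc1OS(=O)(=O)c1ccc(C)cc1
A7 | alternative 2 | (1S,2R,3R)-2-{[(tert-butyldiphenylsilyl)oxy]methyl}-7-hydroxy-6-methoxy-1-[3-methoxy-4-(tosyloxy)phenyl]-1,2,3,4-tetrahydronaphthalene-3-carbaldehyde | COc1cc([C@H]2c3cc(O)c(OC)cc3C[C@@H](C=O)[C@@H]2CO[Si](c4ccccc4)(c4ccccc4)C(C)(C)C)ccc1OS(=O)(=O)c1ccc(C)cc1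
A8 | alternative 3 | 4-[4-(benzyloxy)-3-methoxybenzyl]-3-{[(tert-butyldiphenylsilyl)oxy]methyl}tetrahydrofuran-2-ol (3,4-cis, ring C3 and C4 configured as C2 and C3 of the target, anomeric mixture) | OC1OC[C@H](Cc2ccc(OCc3ccccc3)c(OC)c2)[C@@H]1CO[Si](c1ccccc1)(c1ccccc1)C(C)(C)C
A9 | alternative 3 | [(1S,2R,3R)-7-(benzyloxy)-2-{[(tert-butyldiphenylsilyl)oxy]methyl}-1-(4-hydroxy-3-methoxyphenyl)-6-methoxy-1,2,3,4-tetrahydronaphthalen-3-yl]methanol | COc1cc([C@H]2c3cc(OCc4ccccc4)c(OC)cc3C[C@@H](CO)[C@@H]2CO[Si](c4ccccc4)(c4ccccc4)C(C)(C)C)ccc1O
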